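- If your hunch is that more gas buys more target in ash at 1.5 h, we read the runs the other way.

| setting | ash | cedar | flask |
|---|---|---|---|
| substrate | 0.050 M | 0.10 M | 0.050 M |
| gas phase | 1.8 mM (held) | 1.8 mM (held) | 1.8 mM (held) |
| remark | the very flask that is asked about, followed so far | run made earlier |  |
| time |  |  | 1.5 h |

- ash (time / min: target / %, substrate / %): 6.00: 11.3, 85.3; 15.0: 20.5, 67.1; 30.0: 23.5, 44.0; 50.0: 21.7, 23.4
- cedar (time / min: target / %, substrate / %): 25.0: 19.5, 58.9; 50.0: 21.1, 31.2; 60.0: 21.5, 23.7; 90.0: 16.6, 9.4

(each reading ± 0.5 percentage points)

- at the start none of the gas is dissolved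
- on the list of suspects stand: gas phase <-> dissolved gas; substrate + dissolved gas -> target; dissolved gas + target -> over-reacted product; dissolved gas + target -> over-reaction product; dissolved gas -> decomposed reagent; target <-> isomer of the product

* amount of target at 1.5 h, in percent of the substrate charged
* the change that raises the amount of target at 1.5 h, in percent of the substrate charged most ("none" if none brings more than 2 percentage points) (red / violet / none)
* amount of target at 1.5 h, in percent of the substrate charged, after red

- red: doubling the saturation concentration of gas phase, all else as stated
- violet: doubling the transfer coefficient of the gas phase, all else as stated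

- Saturation at 1.8 mM is far below the 0.050 M of substrate, so dissolved gas is supplied as it is used, and if [dissolved gas] stays near level, substrate decays pseudo-first-order.
- Substrate in ash falls at 0.0294 min⁻¹, which puts ash at 2.65 at 1.5 h on the gas clock, the natural log of substrate charged over substrate left; cedar at that same time read 2.36, with 16.6% target.
- At like substrate, target read 21.7% in ash and 21.5% in cedar despite cedar's 0.10 M charge, so we carry over cedar's last two readings, which lose 0.280 of log target per unit of clock, and ash, ahead of cedar by 0.290, should hold 15.3%.
- Target readings in ash already fall, so we expect red and violet, both pushing the clock on, to lower it, and we say none; a doubled clock after red gives 7.32%.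
- The forecast put target at 14.3%, below our figure, and at 4% after red, with none as best change, the time being “already past the maximum”.
- The flask gives 15.5%, and 6.36% after red, with none as best change: red moves target by −9.2 percentage points and violet by −1.2 points.

    gas phase ⇌ dissolved gas, rate k1*(csat - [dissolved gas]) (kL = 0.0420 s⁻¹)
    substrate + dissolved gas → target (k = 0.350 M⁻¹ s⁻¹)
    dissolved gas + target → over-reacted product (k = 0.0720 M⁻¹ s⁻¹)
    dissolved gas + target → over-reaction product (k = 0.190 M⁻¹ s⁻¹)
    dissolved gas → decomposed reagent (k = 3.90 × 10⁻⁴ s⁻¹)
    target ⇌ isomer of the product (K = 2.30, k = 9.40 × 10⁻⁴ s⁻¹)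

- At 0.750 h the flask held 27.4% substrate still feeding 22.1% target; by 1.50 h substrate was 6.06% against the clock's 7.07%, and target stood at 15.5% beside 29.1% over-reaction product. Read at 2.5 h, the same flask is put by our clock at 4.42, which gives 9.33% target where it holds 9.82%.

(The earlier runs and the new flask are calculated from invented constants; noise was put on by code.)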